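Assumption: 2,3:5,6-di-O-isopropylidene-α-D-mannofuranose (diacetone mannose, one step from D-mannose) is taken as the cheap catalogue starting material; 3-bromopropenyl benzoate is not assumed to be on sale and is made in step 5.

**Retrosynthetic overview**
1. Target 12 ⇒ acyclic triol diene 11: the only ring, the cyclohexene, is closed last by ring-closing metathesis (C2=C3).
2. 11 ⇒ α-hydroxy aldehyde 9 + bromo enol ester 8: the C4–C5 bond joins two carbonyl carbons. The carbonyl carbon of acrolein, carried as a γ-benzoyloxyallylindium (an α-hydroxyallyl anion equivalent), attacks the chelated aldehyde, sets C4 and C5 and brings the C4 benzoate with it.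
3. 9 ⇐ vinyl dioxolane aldehyde 5 ⇐ diacetone mannose 1: C1 and C6 of the target are C2 and C3 of D-mannose. The quaternary C1 comes from a formaldehyde aldol, the vinyl from a Wittig reaction, and sugar C5/C6 are excised with periodic acid.

**Route**

Step 1
Reactants: 1 2,3:5,6-di-O-isopropylidene-α-D-mannofuranose
Product: 2 2-C-(hydroxymethyl)-2,3:5,6-di-O-isopropylidene-D-mannofuranose (anomer mixture)
Conditions: 37% aq. CH2O (excess), K2CO3, MeOH, reflux, 24–48 h
Reagents that add atoms: formaldehyde, C=O
Why: Crossed aldol (Ho type): the ring-opened aldehyde enolises at C2 and adds reversibly to formaldehyde, and only the adduct that keeps C1 cis to C4 on the dioxolane can re-close to the cis-fused furanose lactol, so the quaternary carbinol (future C1) forms with retention of the manno C2–O configuration while lactol formation blocks Cannizzaro reduction.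

Step 2
Reactants: 2 2-C-(hydroxymethyl)-2,3:5,6-di-O-isopropylidene-D-mannofuranose
Product: 3 1,2-dideoxy-3-C-(hydroxymethyl)-3,4:6,7-di-O-isopropylidene-D-manno-hept-1-enitol (free OH on the branch CH2OH and at C5)
Conditions: Ph3PCH3Br (4 equiv), KOtBu, THF, 0 °C → rt
Reagents that add atoms: methyltriphenylphosphonium bromide, C[P+](c1ccccc1)(c1ccccc1)c1ccccc1.[Br-]
Why: Wittig methylenation of the hydroxy-aldehyde tautomer of the lactol puts the vinyl group on the quaternary carbon and frees the sugar C4 hydroxyl, with no stereocentre touched.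

Step 3
Reactants: 3 1,2-dideoxy-3-C-(hydroxymethyl)-3,4:6,7-di-O-isopropylidene-D-manno-hept-1-enitol
Product: 4 3-C-(benzoyloxymethyl)-1,2-dideoxy-3,4:6,7-di-O-isopropylidene-D-manno-hept-1-enitol (free OH at C5)
Conditions: BzCl (1.05 equiv), pyridine, CH2Cl2, −20 → 0 °C
Reagents that add atoms: benzoyl chloride, O=C(Cl)c1ccccc1
Why: Chemoselective O-acylation: the primary hydroxyl reacts much faster than the secondary hydroxyl wedged between two dioxolane rings, so the first benzoate of the target is placed cleanly.

Step 4
Reactants: 4 3-C-(benzoyloxymethyl)-1,2-dideoxy-3,4:6,7-di-O-isopropylidene-D-manno-hept-1-enitol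
Product: 5 [(4S,5R)-5-formyl-2,2-dimethyl-4-vinyl-1,3-dioxolan-4-yl]methyl benzoate (formyl cis to vinyl)
Conditions: H5IO6 (2.5 equiv), EtOAc, rt
Reagents that add atoms: none
Why: Periodic acid first hydrolyses the more labile terminal acetonide and then carries out two Malaprade glycol cleavages on the resulting triol, excising the two terminal carbons and leaving the aldehyde, while the fully substituted internal dioxolane and both stereocentres survive.

Step 5
Reactants: 6 acrolein; 7 benzoyl bromide
Product: 8 3-bromoprop-1-en-1-yl benzoate (E/Z mixture, used as such)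
Conditions: ZnCl2 (cat.), CH2Cl2, −20 °C → rt
Reagents that add atoms: none
Why: ZnCl2-catalysed 1,4-addition of the acyl bromide to the enal (O-acylation with conjugate delivery of bromide) gives the γ-bromo enol ester, in which the former carbonyl carbon of acrolein is primed to act as a nucleophile.

Step 6
Reactants: 5 [(4S,5R)-5-formyl-2,2-dimethyl-4-vinyl-1,3-dioxolan-4-yl]methyl benzoate; 8 3-bromoprop-1-en-1-yl benzoate
Product: 11 (2S,3S,4S,5R)-5-(benzoyloxy)-2,3,4-trihydroxy-2-vinylhept-6-en-1-yl benzoate, via dihydroxy aldehyde 9 (not isolated), via allylindium dibromide 10 (not isolated)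
Conditions: (i) TFA–H2O 4:1, 0 °C, 1 h, evaporate; (ii) 8 (2 equiv), In powder (2 equiv), THF–H2O 1:1, rt, ultrasound
Reagents that add atoms: none
Why: Acid hydrolysis unmasks the α-hydroxy aldehyde, and in the indium-mediated Barbier acyloxyallylation the γ-benzoyloxyallylindium attacks through its oxygen-bearing carbon a Cram-chelated aldehyde (trivalent indium bridging C=O and the α-OH, attack anti to the bulky quaternary carbon), giving the new C5 hydroxyl threo to the C6 hydroxyl and, through the cyclic transition state, the C4 benzoate erythro to it, which is the lyxo preference known for unprotected aldoses.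

Step 7
Reactants: 11 (2S,3S,4S,5R)-5-(benzoyloxy)-2,3,4-trihydroxy-2-vinylhept-6-en-1-yl benzoate
Product: 12 [(1S,4R,5S,6S)-4-(benzoyloxy)-1,5,6-trihydroxycyclohex-2-en-1-yl]methyl benzoate
Conditions: second-generation Grubbs catalyst, RuCl2(=CHPh)(PCy3)(H2IMes) (5 mol%), CH2Cl2, 40 °C
Reagents that add atoms: none
Why: Ring-closing olefin metathesis of the 1,7-diene closes the cyclohexene with loss of ethylene, and the ruthenium carbene tolerates the free hydroxyls and benzoates and leaves all four stereocentres untouched.

**Compound list**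
1 | 2,3:5,6-di-O-isopropylidene-α-D-mannofuranose | O[C@@H]1[C@H]2OC(C)(C)O[C@H]2[C@H](O1)[C@H]1COC(C)(C)O1 | starting material
2 | 2-C-(hydroxymethyl)-2,3:5,6-di-O-isopropylidene-D-mannofuranose (anomeric centre not defined) | OC1[C@@]2(CO)OC(C)(C)O[C@H]2[C@H](O1)[C@H]1COC(C)(C)O1 | intermediate
3 | 1,2-dideoxy-3-C-(hydroxymethyl)-3,4:6,7-di-O-isopropylidene-D-manno-hept-1-enitol | C=C[C@@]1(CO)OC(C)(C)O[C@H]1[C@H](O)[C@H]1COC(C)(C)O1 | intermediate
4 | 3-C-(benzoyloxymethyl)-1,2-dideoxy-3,4:6,7-di-O-isopropylidene-D-manno-hept-1-enitol | C=C[C@@]1(COC(=O)c2ccccc2)OC(C)(C)O[C@H]1[C@H](O)[C@H]1COC(C)(C)O1 | intermediate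
5 | [(4S,5R)-5-formyl-2,2-dimethyl-4-vinyl-1,3-dioxolan-4-yl]methyl benzoate | C=C[C@@]1(COC(=O)c2ccccc2)OC(C)(C)O[C@H]1C=O | intermediate
6 | acrolein | C=CC=O | starting material
7 | benzoyl bromide | O=C(Br)c1ccccc1 | starting material
8 | 3-bromoprop-1-en-1-yl benzoate (E/Z mixture) | BrCC=COC(=O)c1ccccc1 | intermediate
9 | (2S,3R)-2,3-dihydroxy-4-oxo-2-vinylbutyl benzoate | C=C[C@](O)(COC(=O)c1ccccc1)[C@@H](O)C=O | intermediate
10 | [3-(benzoyloxy)prop-2-en-1-yl]indium dibromide (simplest formulation of the allylindium sesquibromide) | O=C(OC=CC[In](Br)Br)c1ccccc1 | intermediate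
11 | (2S,3S,4S,5R)-5-(benzoyloxy)-2,3,4-trihydroxy-2-vinylhept-6-en-1-yl benzoate | C=C[C@@H](OC(=O)c1ccccc1)[C@@H](O)[C@H](O)[C@@](O)(COC(=O)c1ccccc1)C=C | intermediate
12 | [(1S,4R,5S,6S)-4-(benzoyloxy)-1,5,6-trihydroxycyclohex-2-en-1-yl]methyl benzoate | O=C(OC[C@@]1(O)C=C[C@@H](OC(=O)c2ccccc2)[C@@H](O)[C@@H]1O)c1ccccc1 | target

**Step count**
Total: 7 steps. Longest linear sequence: 6 steps (1 → 2 → 3 → 4 → 5 → 11 → 12); step 5 is the one-step side branch that makes 8.

**Three steps most likely to fail, with fallbacks**

Step 6 (the coupling). The free hydroxy aldehyde 9 is fragile, the lyxo selectivity is only moderate, and the C4 benzoate can migrate to the neighbouring C5 hydroxyl. The fallback sets out from 5 with the acetonide left on and lets a chiral catalyst, not a chelate, decide the stereochemistry. Acrolein 6 and benzoic anhydride (cat. H2SO4) give prop-2-ene-1,1-diyl dibenzoate F3. Aldehyde 5 and this donor, with [Ir(cod)Cl]2, SEGPHOS (the antipode that gives the 4R,5R pair), 4-chloro-3-nitrobenzoic acid, K3PO4 and i-PrOH in THF at 60 °C, undergo anti-selective transfer-hydrogenative (α-benzoyloxy)allylation to the diene acetonide F4. Ring-closing metathesis under the step 7 conditions gives the cyclohexene acetonide F5, and TFA–H2O removes the acetonide, coming back to the route at 12.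

Step 2 (Wittig on the aldol lactol). The potassium alkoxide of the β-hydroxy aldehyde can fragment by retro-aldol before the ylide captures it. The fallback sets out from 2: Me3SiCH2MgCl (5 equiv, THF, 0 °C → rt) adds to the masked aldehyde, whose chelated magnesium aldolate does not fragment, to give the β-hydroxysilane F1. KH in THF then effects Peterson elimination, coming back to the route at 3.

Step 4 (one-pot hydrolysis and cleavage). If the internal acetonide also opens under the acidic oxidant, the C1–C6 diol of the future target is destroyed. The fallback sets out from 4 and decouples the two events: 70% aq. AcOH at 40 °C removes only the terminal acetonide, and the hept-1-ene-5,6,7-triol F2 is isolated. NaIO4 (2.2 equiv) in THF–pH 7 phosphate buffer then cleaves it under neutral conditions, coming back to the route at 5.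

Further compounds
F1 | step 2 | β-hydroxysilane: 1-deoxy-3-C-(hydroxymethyl)-3,4:6,7-di-O-isopropylidene-1-(trimethylsilyl)heptitol, D-manno at C3–C6, C2 epimer mixture | C[Si](C)(C)CC(O)[C@@]1(CO)OC(C)(C)O[C@H]1[C@H](O)[C@H]1COC(C)(C)O1
F2 | step 4 | hept-1-ene-5,6,7-triol: 3-C-(benzoyloxymethyl)-1,2-dideoxy-3,4-O-isopropylidene-D-manno-hept-1-enitol | C=C[C@@]1(COC(=O)c2ccccc2)OC(C)(C)O[C@H]1[C@H](O)[C@H](O)CO
F3 | step 6 | prop-2-ene-1,1-diyl dibenzoate | C=CC(OC(=O)c1ccccc1)OC(=O)c1ccccc1
F4 | step 6 | diene acetonide (11 with the C2 and C3 oxygens bridged by isopropylidene) | C=C[C@@H](OC(=O)c1ccccc1)[C@@H](O)[C@@H]1OC(C)(C)O[C@]1(COC(=O)c1ccccc1)C=C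
F5 | step 6 | cyclohexene acetonide (12 with the C1 and C6 oxygens bridged by isopropylidene) | C1=C[C@@H](OC(=O)c2ccccc2)[C@@H](O)[C@@H]2OC(C)(C)O[C@]12COC(=O)c1ccccc1
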